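The 13-membered carbocycle is opened between the ring methylene C6 and the tertiary allylic carbinol carbon C7, which sits next to the C8=C9 (E)-alkene. That allylic C–O site allows polarity reversal: the acyclic precursor carries an (S)-secondary allylic diisopropylcarbamate at C7 and a primary pinacol boronate at C6. In situ lithiation, ring-closing borylation (14-membered boronate) and a stereospecific 1,2-metallate shift contract to the carbocycle, unite two nucleophilic carbons and, after oxidation, deliver the 7R carbinol from a bought butynol stereocentre. C1 and C13 come from an Evans aldol followed by a Fráter–Seebach alkylation, C10 from a Rh-catalysed 1,4-addition.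

Key step: step 16

Remark on numbering: ring atoms are C1 (CH–OAc), C2, C3(CH3)=C4, C5, C6, C7 (C(CH3)OH), C8=C9, C10 (CH–iPr), C11, C12, C13 (C(CH3)CHO); the same numbers are used for open-chain compounds.
Assumption: in step 9 the (S)-BINAP–Rh catalyst is taken to attack the enoate face predicted by the model for (E)-enones; the ligand antipode would be used if the other face reacts.

Step 1
Reactants: 1 tert-butyl(but-3-yn-1-yloxy)dimethylsilane; 2 oxirane
Product: 4 (3E)-6-(tert-butyldimethylsilyloxy)-4-methylhex-3-en-1-ol, via alkenyldimethylalane 3 (not isolated)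
Conditions: Me3Al, Cp2ZrCl2 (cat.), CH2Cl2, 0 °C → rt; n-BuLi, THF/hexane, −78 °C; oxirane, −78 → 0 °C; 1 M HCl
Reagents that add atoms: trimethylaluminium, C[Al](C)C
Why: Negishi Zr-catalysed carboalumination adds CH3–Al syn across the terminal alkyne (CH3 to the internal carbon) and the derived alanate opens oxirane with retention, which fixes the (E)-C3=C4 alkene and delivers C5–C6.

Step 2
Reactants: 4 (3E)-6-(tert-butyldimethylsilyloxy)-4-methylhex-3-en-1-ol
Product: 5 tert-butyl{[(3E)-6-chloro-3-methylhex-3-en-1-yl]oxy}dimethylsilane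
Conditions: NCS, PPh3, THF, 0 °C → rt
Reagents that add atoms: N-chlorosuccinimide, O=C1CCC(=O)N1Cl
Why: Appel-type chlorination of the primary alcohol gives a chloride that should survive to step 15 as the placeholder for boron at C6.

Step 3
Reactants: 5 tert-butyl{[(3E)-6-chloro-3-methylhex-3-en-1-yl]oxy}dimethylsilane
Product: 6 (3E)-6-chloro-3-methylhex-3-en-1-ol
Conditions: CSA (cat.), MeOH, 0 °C → rt
Reagents that add atoms: none
Why: Acid-catalysed methanolysis cleaves the primary silyl ether and leaves the homoallylic chloride and the alkene untouched.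

Step 4
Reactants: 6 (3E)-6-chloro-3-methylhex-3-en-1-ol
Product: 7 (3E)-6-chloro-3-methylhex-3-enal
Conditions: Dess–Martin periodinane, NaHCO3, CH2Cl2, 0 °C; used crude
Reagents that add atoms: none
Why: Buffered Dess–Martin oxidation should give the β,γ-unsaturated aldehyde without moving the alkene into conjugation if it is used at once.

Step 5
Reactants: 7 (3E)-6-chloro-3-methylhex-3-enal; 8 (R)-4-benzyl-3-propanoyl-1,3-oxazolidin-2-one
Product: 10 (4R)-4-benzyl-3-[(2R,3S,5E)-8-chloro-3-hydroxy-2,5-dimethyloct-5-enoyl]-1,3-oxazolidin-2-one, via boron enolate 9 (not isolated)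
Conditions: n-Bu2BOTf, i-Pr2NEt, CH2Cl2, −78 → 0 °C; 7, −78 → 0 °C; pH 7 buffer, MeOH, H2O2
Reagents that add atoms: none
Why: Evans syn-aldol through the (Z)-boron enolate and a Zimmerman–Traxler chair; the (R)-auxiliary sets C1 as S (the C13–H centre formed here is temporary).

Step 6
Reactants: 10 (4R)-4-benzyl-3-[(2R,3S,5E)-8-chloro-3-hydroxy-2,5-dimethyloct-5-enoyl]-1,3-oxazolidin-2-one
Product: 11 methyl (2R,3S,5E)-8-chloro-3-hydroxy-2,5-dimethyloct-5-enoate
Conditions: NaOMe (cat.), MeOH, 0 °C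
Reagents that add atoms: methanol, CO
Why: Methoxide transesterification removes the auxiliary at the exocyclic carbonyl and gives the methyl ester needed for dianion chemistry.

Step 7
Reactants: 12 (S)-but-3-yn-2-ol
Product: 13 (S)-but-3-yn-2-yl N,N-diisopropylcarbamate
Conditions: i-Pr2NCOCl, Et3N, CH2Cl2, reflux
Reagents that add atoms: N,N-diisopropylcarbamoyl chloride, CC(C)N(C(C)C)C(Cl)=O
Why: O-carbamoylation of the bought alcohol installs the group that later activates C7; its stereocentre becomes C7.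

Step 8
Reactants: 13 (S)-but-3-yn-2-yl N,N-diisopropylcarbamate
Product: 14 (2S,3E)-4-(4,4,5,5-tetramethyl-1,3,2-dioxaborolan-2-yl)but-3-en-2-yl N,N-diisopropylcarbamate
Conditions: pinacolborane, Cp2Zr(H)Cl (5 mol%), Et3N (10 mol%), neat, 60 °C
Reagents that add atoms: pinacolborane, CC1(C)OBOC1(C)C
Why: Zr-catalysed syn-hydroboration of the terminal alkyne places boron at the terminal carbon and gives the (E)-alkenylboronate.

Step 9
Reactants: 14 (2S,3E)-4-(4,4,5,5-tetramethyl-1,3,2-dioxaborolan-2-yl)but-3-en-2-yl N,N-diisopropylcarbamate; 15 methyl (2E)-4-methylpent-2-enoate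
Product: 16 methyl (3S,4E,6S)-6-[(diisopropylcarbamoyl)oxy]-3-(propan-2-yl)hept-4-enoate
Conditions: [Rh(cod)OH]2 (2.5 mol%), (S)-BINAP (6 mol%), dioxane/H2O 10:1, 50 °C
Reagents that add atoms: none
Why: Hayashi–Miyaura Rh-catalysed asymmetric 1,4-addition of the alkenyl group to the (E)-enoate; the chiral ligand controls the enoate face and sets C10 (S), with the (E)-C8=C9 geometry retained.

Step 10
Reactants: 16 methyl (3S,4E,6S)-6-[(diisopropylcarbamoyl)oxy]-3-(propan-2-yl)hept-4-enoate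
Product: 17 (2S,3E,5S)-7-hydroxy-5-(propan-2-yl)hept-3-en-2-yl N,N-diisopropylcarbamate
Conditions: LiBH4, MeOH (1 equiv), THF, 0 °C → rt; aq. NH4Cl
Reagents that add atoms: none
Why: Borohydride reduction of the methyl ester; the hindered N,N-diisopropylcarbamate should not react.

Step 11
Reactants: 17 (2S,3E,5S)-7-hydroxy-5-(propan-2-yl)hept-3-en-2-yl N,N-diisopropylcarbamate
Product: 18 (2S,3E,5S)-7-iodo-5-(propan-2-yl)hept-3-en-2-yl N,N-diisopropylcarbamate
Conditions: I2, PPh3, imidazole, CH2Cl2, 0 °C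
Reagents that add atoms: iodine, II
Why: Appel iodination of the primary alcohol gives the C12 electrophile.

Step 12
Reactants: 11 methyl (2R,3S,5E)-8-chloro-3-hydroxy-2,5-dimethyloct-5-enoate; 18 (2S,3E,5S)-7-iodo-5-(propan-2-yl)hept-3-en-2-yl N,N-diisopropylcarbamate
Product: 20 methyl (2S,3S,5E)-8-chloro-2-{(3S,4E,6S)-6-[(diisopropylcarbamoyl)oxy]-3-(propan-2-yl)hept-4-en-1-yl}-3-hydroxy-2,5-dimethyloct-5-enoate, via dilithium alkoxide-enolate 19 (not isolated)
Conditions: LDA (2.05 equiv), THF, −78 → −20 °C; 18, HMPA, −78 → −10 °C; aq. NH4Cl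
Reagents that add atoms: none
Why: Fráter–Seebach alkylation: the chelated dianion is alkylated on the face trans to the C2 chain, so C1 relays to the quaternary C13 (S), with the new C12 chain anti and the methyl syn to the C1 oxygen.

Step 13
Reactants: 20 methyl (2S,3S,5E)-8-chloro-2-{(3S,4E,6S)-6-[(diisopropylcarbamoyl)oxy]-3-(propan-2-yl)hept-4-en-1-yl}-3-hydroxy-2,5-dimethyloct-5-enoate
Product: 21 (2R,3S,5E)-8-chloro-2-{(3S,4E,6S)-6-[(diisopropylcarbamoyl)oxy]-3-(propan-2-yl)hept-4-en-1-yl}-2,5-dimethyloct-5-ene-1,3-diol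
Conditions: LiAlH4, THF, 0 °C; Fieser work-up
Reagents that add atoms: none
Why: Hydride reduction of the neopentyl ester at 0 °C, where the diisopropylcarbamate and the primary chloride should survive; the CH2OH is the later CHO.

Step 14
Reactants: 21 (2R,3S,5E)-8-chloro-2-{(3S,4E,6S)-6-[(diisopropylcarbamoyl)oxy]-3-(propan-2-yl)hept-4-en-1-yl}-2,5-dimethyloct-5-ene-1,3-diol
Product: 22 bis(tert-butyldimethylsilyl) ether of 21
Conditions: TBSOTf, 2,6-lutidine, CH2Cl2, −78 → 0 °C
Reagents that add atoms: tert-butyldimethylsilyl triflate, CC(C)(C)[Si](C)(C)OS(=O)(=O)C(F)(F)F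
Why: Silyl triflate silylation protects both the primary and the hindered secondary hydroxyl as base-stable ethers for the lithiation.

Step 15
Reactants: 22 bis(tert-butyldimethylsilyl) ether of 21
Product: 23 C6 pinacol boronate of 22 (Bpin in place of Cl)
Conditions: B2pin2, CuI (10 mol%), PPh3 (13 mol%), LiOMe, n-Bu4NI (20 mol%), DMF, 35 °C
Reagents that add atoms: bis(pinacolato)diboron, CC1(C)OB(OC1(C)C)B1OC(C)(C)C(C)(C)O1
Why: Cu-catalysed borylation of the primary alkyl chloride (iodide-assisted); the poor carbamate leaving group and the hindered γ-carbon should prevent allylic borylation.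

Step 16
Reactants: 23 C6 pinacol boronate of 22
Product: 26 (1S,3E,7R,8E,10S,13R)-1-(tert-butyldimethylsilyloxy)-13-[(tert-butyldimethylsilyloxy)methyl]-3,7,13-trimethyl-10-(propan-2-yl)cyclotrideca-3,8-dien-7-ol, via lithium boronate complex 24 (not isolated), via tertiary boronic ester 25 (not isolated)
Conditions: LiTMP (1.3 equiv, slow addition), THF, −78 °C, 1 mM; MgBr2·OEt2, MeOH, −78 → 40 °C; 2 M NaOH, 30% H2O2, 0 °C → rt
Reagents that add atoms: hydrogen peroxide, OO
Why: Proposed new method: LiTMP, which unlike alkyllithiums does not bind a pinacol boronate irreversibly, removes the allylic α-carbamoyloxy proton at C7 with retention; the lithiated carbamate is captured at once by the tethered C6–Bpin with retention to close the 14-membered cyclic boronate 24, and on warming C6 shifts from boron to C7 anti to the departing carbamate (1,2-metallate rearrangement, inversion), which forms the C6–C7 bond and contracts the ring to the 13-membered carbocycle 25. The closest known reactions are the intermolecular lithiation–borylation of enantioenriched secondary allylic carbamates with alkyl boronic esters and the in situ amide-base homologations of boronic esters (lithiated epoxides, LiCHCl2); the tethered, macrocyclising variant is new. The ring closes by macrocyclic B–C bond formation followed by a stereospecific ring contraction, not by a direct 13-membered C–C closure. The one new stereocentre, C7, is controlled by the (S)-carbamate centre (retention, then inversion, then oxidation with retention: the oxygen keeps its place and C6 takes the place of H, giving 7R). The step needs α- over γ-borylation (established for secondary allylic carbamates), configurational integrity of the lithiated carbamate (in situ capture at −78 °C) and intra- over intermolecular borylation (1 mM, slow base addition); silyl ethers, both alkenes and the quaternary centre are inert to the base.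

Step 17
Reactants: 26 (1S,3E,7R,8E,10S,13R)-1-(tert-butyldimethylsilyloxy)-13-[(tert-butyldimethylsilyloxy)methyl]-3,7,13-trimethyl-10-(propan-2-yl)cyclotrideca-3,8-dien-7-ol
Product: 27 (1S,3E,7R,8E,10S,13R)-13-(hydroxymethyl)-3,7,13-trimethyl-10-(propan-2-yl)cyclotrideca-3,8-diene-1,7-diol
Conditions: TBAF, THF, rt → 40 °C
Reagents that add atoms: none
Why: Fluoride desilylation under non-acidic conditions spares the tertiary allylic alcohol.

Step 18
Reactants: 27 (1S,3E,7R,8E,10S,13R)-13-(hydroxymethyl)-3,7,13-trimethyl-10-(propan-2-yl)cyclotrideca-3,8-diene-1,7-diol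
Product: 28 (1S,3E,7R,8E,10S,13S)-1,7-dihydroxy-3,7,13-trimethyl-10-(propan-2-yl)cyclotrideca-3,8-diene-13-carbaldehyde
Conditions: TEMPO (cat.), PhI(OAc)2, CH2Cl2, rt
Reagents that add atoms: none
Why: Oxoammonium (TEMPO) oxidation is selective for the primary alcohol over the hindered secondary and the tertiary one.

Step 19
Reactants: 28 (1S,3E,7R,8E,10S,13S)-1,7-dihydroxy-3,7,13-trimethyl-10-(propan-2-yl)cyclotrideca-3,8-diene-13-carbaldehyde
Product: 29 (1S,3E,7R,8E,10S,13S)-13-formyl-7-hydroxy-3,7,13-trimethyl-10-(propan-2-yl)cyclotrideca-3,8-dien-1-yl acetate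
Conditions: Ac2O, pyridine, DMAP (cat.), CH2Cl2, 0 °C → rt
Reagents that add atoms: acetic anhydride, CC(=O)OC(C)=O
Why: DMAP-catalysed acetylation should take the secondary C1–OH only, since the tertiary C7–OH is much slower and the quaternary C13 excludes β-elimination.

Compound list
1 | tert-butyl(but-3-yn-1-yloxy)dimethylsilane | C#CCCO[Si](C)(C)C(C)(C)C | starting material
2 | oxirane | C1CO1 | starting material
3 | [(1E)-4-(tert-butyldimethylsilyloxy)-2-methylbut-1-en-1-yl]dimethylalane | C[Al](C)/C=C(\C)CCO[Si](C)(C)C(C)(C)C | intermediate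
4 | (3E)-6-(tert-butyldimethylsilyloxy)-4-methylhex-3-en-1-ol | OCC/C=C(\C)CCO[Si](C)(C)C(C)(C)C | intermediate
5 | tert-butyl{[(3E)-6-chloro-3-methylhex-3-en-1-yl]oxy}dimethylsilane | ClCC/C=C(\C)CCO[Si](C)(C)C(C)(C)C | intermediate
6 | (3E)-6-chloro-3-methylhex-3-en-1-ol | ClCC/C=C(\C)CCO | intermediate
7 | (3E)-6-chloro-3-methylhex-3-enal | ClCC/C=C(\C)CC=O | intermediate
8 | (R)-4-benzyl-3-propanoyl-1,3-oxazolidin-2-one | CCC(=O)N1[C@H](Cc2ccccc2)COC1=O | starting material
9 | (Z)-dibutylboron enolate of 8 | C/C=C(\OB(CCCC)CCCC)N1[C@H](Cc2ccccc2)COC1=O | intermediate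
10 | (4R)-4-benzyl-3-[(2R,3S,5E)-8-chloro-3-hydroxy-2,5-dimethyloct-5-enoyl]-1,3-oxazolidin-2-one | ClCC/C=C(\C)C[C@H](O)[C@@H](C)C(=O)N1[C@H](Cc2ccccc2)COC1=O | intermediate
11 | methyl (2R,3S,5E)-8-chloro-3-hydroxy-2,5-dimethyloct-5-enoate | ClCC/C=C(\C)C[C@H](O)[C@@H](C)C(=O)OC | intermediate
12 | (S)-but-3-yn-2-ol | C#C[C@H](C)O | starting material
13 | (S)-but-3-yn-2-yl N,N-diisopropylcarbamate | C#C[C@H](C)OC(=O)N(C(C)C)C(C)C | intermediate
14 | (2S,3E)-4-(4,4,5,5-tetramethyl-1,3,2-dioxaborolan-2-yl)but-3-en-2-yl N,N-diisopropylcarbamate | C[C@H](OC(=O)N(C(C)C)C(C)C)/C=C/B1OC(C)(C)C(C)(C)O1 | intermediate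
15 | methyl (2E)-4-methylpent-2-enoate | COC(=O)/C=C/C(C)C | starting material
16 | methyl (3S,4E,6S)-6-[(diisopropylcarbamoyl)oxy]-3-(propan-2-yl)hept-4-enoate | COC(=O)C[C@@H](C(C)C)/C=C/[C@H](C)OC(=O)N(C(C)C)C(C)C | intermediate
17 | (2S,3E,5S)-7-hydroxy-5-(propan-2-yl)hept-3-en-2-yl N,N-diisopropylcarbamate | OCC[C@@H](C(C)C)/C=C/[C@H](C)OC(=O)N(C(C)C)C(C)C | intermediate
18 | (2S,3E,5S)-7-iodo-5-(propan-2-yl)hept-3-en-2-yl N,N-diisopropylcarbamate | ICC[C@@H](C(C)C)/C=C/[C@H](C)OC(=O)N(C(C)C)C(C)C | intermediate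
19 | dilithium alkoxide–enolate of 11 | ClCC/C=C(\C)C[C@H](O[Li])C(C)=C(O[Li])OC | intermediate
20 | methyl (2S,3S,5E)-8-chloro-2-{(3S,4E,6S)-6-[(diisopropylcarbamoyl)oxy]-3-(propan-2-yl)hept-4-en-1-yl}-3-hydroxy-2,5-dimethyloct-5-enoate | ClCC/C=C(\C)C[C@H](O)[C@@](C)(C(=O)OC)CC[C@@H](C(C)C)/C=C/[C@H](C)OC(=O)N(C(C)C)C(C)C | intermediate
21 | (2R,3S,5E)-8-chloro-2-{(3S,4E,6S)-6-[(diisopropylcarbamoyl)oxy]-3-(propan-2-yl)hept-4-en-1-yl}-2,5-dimethyloct-5-ene-1,3-diol | ClCC/C=C(\C)C[C@H](O)[C@@](C)(CO)CC[C@@H](C(C)C)/C=C/[C@H](C)OC(=O)N(C(C)C)C(C)C | intermediate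
22 | 1,3-bis(tert-butyldimethylsilyl) ether of 21 | ClCC/C=C(\C)C[C@H](O[Si](C)(C)C(C)(C)C)[C@@](C)(CO[Si](C)(C)C(C)(C)C)CC[C@@H](C(C)C)/C=C/[C@H](C)OC(=O)N(C(C)C)C(C)C | intermediate
23 | pinacol boronate of 22 (Bpin at C6 in place of Cl) | CC1(C)OB(CC/C=C(\C)C[C@H](O[Si](C)(C)C(C)(C)C)[C@@](C)(CO[Si](C)(C)C(C)(C)C)CC[C@@H](C(C)C)/C=C/[C@H](C)OC(=O)N(C(C)C)C(C)C)OC1(C)C | intermediate
24 | lithium ate complex: 14-membered cyclic boronate, boron bridging C6 and C7, C7 still carrying the carbamate | [Li+].CC1(C)O[B-]2(OC1(C)C)CC/C=C(\C)C[C@H](O[Si](C)(C)C(C)(C)C)[C@@](C)(CO[Si](C)(C)C(C)(C)C)CC[C@@H](C(C)C)/C=C/[C@]2(C)OC(=O)N(C(C)C)C(C)C | intermediate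
25 | 13-membered carbocyclic tertiary boronic ester (Bpin on C7 in the place of the later OH; 7S by CIP) | CC(C)(C)[Si](C)(C)O[C@H]1C/C(C)=C/CC[C@@](C)(B2OC(C)(C)C(C)(C)O2)/C=C/[C@H](C(C)C)CC[C@]1(C)CO[Si](C)(C)C(C)(C)C | intermediate
26 | (1S,3E,7R,8E,10S,13R)-1-(tert-butyldimethylsilyloxy)-13-[(tert-butyldimethylsilyloxy)methyl]-3,7,13-trimethyl-10-(propan-2-yl)cyclotrideca-3,8-dien-7-ol | CC(C)(C)[Si](C)(C)O[C@H]1C/C(C)=C/CC[C@@](C)(O)/C=C/[C@H](C(C)C)CC[C@]1(C)CO[Si](C)(C)C(C)(C)C | intermediate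
27 | (1S,3E,7R,8E,10S,13R)-13-(hydroxymethyl)-3,7,13-trimethyl-10-(propan-2-yl)cyclotrideca-3,8-diene-1,7-diol | O[C@H]1C/C(C)=C/CC[C@@](C)(O)/C=C/[C@H](C(C)C)CC[C@]1(C)CO | intermediate
28 | (1S,3E,7R,8E,10S,13S)-1,7-dihydroxy-3,7,13-trimethyl-10-(propan-2-yl)cyclotrideca-3,8-diene-13-carbaldehyde | O[C@H]1C/C(C)=C/CC[C@@](C)(O)/C=C/[C@H](C(C)C)CC[C@]1(C)C=O | intermediate
29 | (1S,3E,7R,8E,10S,13S)-13-formyl-7-hydroxy-3,7,13-trimethyl-10-(propan-2-yl)cyclotrideca-3,8-dien-1-yl acetate | CC(=O)O[C@H]1C/C(C)=C/CC[C@@](C)(O)/C=C/[C@H](C(C)C)CC[C@]1(C)C=O | target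

Total steps: 19. Longest linear sequence: 14 (steps 1–6, then 12–19).

Steps most likely to fail

1. Step 16 (Proposed new method). The amide base may complex or attack the boronate faster than it lithiates the carbamate. The lithiated carbamate may be borylated between molecules (oligomers) or at the γ-carbon, or undergo carbamoyl migration. The ate complex may also revert before the 1,2-shift. Fallback with known chemistry: the C6–C7 bond is made by the established intermolecular lithiation–borylation and the ring is closed at C8=C9 by metathesis. It sets out from 11 and 15 and comes back at 26.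
   - Rh/(S)-BINAP 1,4-addition of potassium vinyltrifluoroborate to 15 would give methyl (3S)-3-(propan-2-yl)pent-4-enoate F1.
   - LiBH4 reduction gives (3S)-3-(propan-2-yl)pent-4-en-1-ol F2, and I2/PPh3/imidazole gives (3S)-5-iodo-3-(propan-2-yl)pent-1-ene F3.
   - Fráter–Seebach alkylation of 11 with F3 (as in step 12) gives methyl (2S,3S,5E)-8-chloro-3-hydroxy-2,5-dimethyl-2-[(3S)-3-(propan-2-yl)pent-4-en-1-yl]oct-5-enoate F4.
   - LiAlH4 gives the (2R,3S)-1,3-diol F5, TBSOTf its bis-TBS ether F6, and Cu-catalysed borylation the pinacol boronate F7.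
   - (S)-But-3-en-2-ol is carbamoylated to (S)-but-3-en-2-yl N,N-diisopropylcarbamate F8.
   - Lithiation of F8 (s-BuLi, TMEDA, Et2O, −78 °C), addition of F7, warming with MgBr2/MeOH and NaOH/H2O2 gives the acyclic (R)-tertiary vinyl carbinol F9, with the C6–C7 bond and the C7 centre in place.
   - Ring-closing metathesis of the two vinyl groups of F9 (Grubbs II, CH2Cl2, 2 mM, 40 °C) closes the (E)-C8=C9 alkene and gives 26.

2. Step 12. The tetrasubstituted dianion may alkylate too slowly with the unactivated primary iodide, so that E2 elimination of the iodide, O-alkylation or retro-aldol cleavage take over. Fallback: the chain is introduced at the more reactive unsubstituted enolate, the methyl last as iodomethane, and C1 is corrected by oxidation and reagent-controlled reduction. It sets out from 7 and 18 and comes back at 20.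
   - A Ti(IV)–BINOL-catalysed Mukaiyama aldol of 7 with 1-methoxy-1-(trimethylsilyloxy)ethene, then fluoride, gives methyl (3R,5E)-8-chloro-3-hydroxy-5-methyloct-5-enoate F10 (catalyst antipode chosen for 3R).
   - Fráter–Seebach alkylation with 18 gives the anti product, methyl (2R,3R,5E)-8-chloro-2-{(3S,4E,6S)-6-[(diisopropylcarbamoyl)oxy]-3-(propan-2-yl)hept-4-en-1-yl}-3-hydroxy-5-methyloct-5-enoate F11.
   - A second dianion formation (LDA, −78 °C, where ester enolisation should outrun carbamate lithiation) and iodomethane give the 3-epimer of 20, methyl (2S,3R,5E)-configured F12, with C13 already correct.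
   - Dess–Martin oxidation gives the β-keto ester F13, and CBS reduction ((R)-Me-CBS, catecholborane, −78 °C; quaternary carbon as the large group) gives 20.

3. Step 9. The β-isopropyl enoate may insert slowly, so that protodeboronation of the alkenylboronate wins, or the facial selectivity may be low. Fallback: C10 is set by enantioselective allylic substitution instead of conjugate addition. It sets out from 15 and 14 and comes back at 17.
   - DIBAL reduction of 15 gives (2E)-4-methylpent-2-en-1-ol F14, and diethyl chlorophosphate/pyridine gives diethyl (2E)-4-methylpent-2-en-1-yl phosphate F15.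
   - Chiral NHC–Cu-catalysed SN2′ substitution of F15 with the alkenylboronate 14 (NaOMe, THF) gives (2S,3E,5R)-5-(propan-2-yl)hepta-3,6-dien-2-yl N,N-diisopropylcarbamate F16, the C10 centre being set by the ligand.
   - 9-BBN hydroboration of the new terminal vinyl group only, then NaBO3, gives 17.

Further compounds
F1 | step 16 | methyl (3S)-3-(propan-2-yl)pent-4-enoate | COC(=O)C[C@@H](C(C)C)C=C
F2 | step 16 | (3S)-3-(propan-2-yl)pent-4-en-1-ol | OCC[C@@H](C(C)C)C=C
F3 | step 16 | (3S)-5-iodo-3-(propan-2-yl)pent-1-ene | ICC[C@@H](C(C)C)C=C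
F4 | step 16 | methyl (2S,3S,5E)-8-chloro-3-hydroxy-2,5-dimethyl-2-[(3S)-3-(propan-2-yl)pent-4-en-1-yl]oct-5-enoate | ClCC/C=C(\C)C[C@H](O)[C@@](C)(C(=O)OC)CC[C@@H](C(C)C)C=C
F5 | step 16 | (2R,3S,5E)-8-chloro-2,5-dimethyl-2-[(3S)-3-(propan-2-yl)pent-4-en-1-yl]oct-5-ene-1,3-diol | ClCC/C=C(\C)C[C@H](O)[C@@](C)(CO)CC[C@@H](C(C)C)C=C
F6 | step 16 | 1,3-bis(tert-butyldimethylsilyl) ether of F5 | ClCC/C=C(\C)C[C@H](O[Si](C)(C)C(C)(C)C)[C@@](C)(CO[Si](C)(C)C(C)(C)C)CC[C@@H](C(C)C)C=C
F7 | step 16 | pinacol boronate of F6 (Bpin in place of Cl) | CC1(C)OB(CC/C=C(\C)C[C@H](O[Si](C)(C)C(C)(C)C)[C@@](C)(CO[Si](C)(C)C(C)(C)C)CC[C@@H](C(C)C)C=C)OC1(C)C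
F8 | step 16 | (S)-but-3-en-2-yl N,N-diisopropylcarbamate | C=C[C@H](C)OC(=O)N(C(C)C)C(C)C
F9 | step 16 | acyclic (R)-tertiary vinyl carbinol, the C8/C9-seco diene of 26 | C=C[C@](C)(O)CC/C=C(\C)C[C@H](O[Si](C)(C)C(C)(C)C)[C@@](C)(CO[Si](C)(C)C(C)(C)C)CC[C@@H](C(C)C)C=C
F10 | step 12 | methyl (3R,5E)-8-chloro-3-hydroxy-5-methyloct-5-enoate | ClCC/C=C(\C)C[C@@H](O)CC(=O)OC
F11 | step 12 | methyl (2R,3R,5E)-8-chloro-2-{(3S,4E,6S)-6-[(diisopropylcarbamoyl)oxy]-3-(propan-2-yl)hept-4-en-1-yl}-3-hydroxy-5-methyloct-5-enoate | ClCC/C=C(\C)C[C@@H](O)[C@H](C(=O)OC)CC[C@@H](C(C)C)/C=C/[C@H](C)OC(=O)N(C(C)C)C(C)C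
F12 | step 12 | methyl (2S,3R,5E)-8-chloro-2-{(3S,4E,6S)-6-[(diisopropylcarbamoyl)oxy]-3-(propan-2-yl)hept-4-en-1-yl}-3-hydroxy-2,5-dimethyloct-5-enoate | ClCC/C=C(\C)C[C@@H](O)[C@@](C)(C(=O)OC)CC[C@@H](C(C)C)/C=C/[C@H](C)OC(=O)N(C(C)C)C(C)C
F13 | step 12 | methyl (2S,5E)-8-chloro-2-{(3S,4E,6S)-6-[(diisopropylcarbamoyl)oxy]-3-(propan-2-yl)hept-4-en-1-yl}-2,5-dimethyl-3-oxooct-5-enoate | ClCC/C=C(\C)CC(=O)[C@@](C)(C(=O)OC)CC[C@@H](C(C)C)/C=C/[C@H](C)OC(=O)N(C(C)C)C(C)C
F14 | step 9 | (2E)-4-methylpent-2-en-1-ol | CC(C)/C=C/CO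
F15 | step 9 | diethyl (2E)-4-methylpent-2-en-1-yl phosphate | CCOP(=O)(OCC)OC/C=C/C(C)C
F16 | step 9 | (2S,3E,5R)-5-(propan-2-yl)hepta-3,6-dien-2-yl N,N-diisopropylcarbamate | C=C[C@@H](C(C)C)/C=C/[C@H](C)OC(=O)N(C(C)C)C(C)C
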